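## The problem

Target 8 is a flat, achiral indole: a benzene ring fused across C3a–C7a to an N-methylpyrrole that carries bromine at C2 and a formyl group at C3, with two further bromines on the adjacent benzenoid carbons C5 and C6. With no stereocenter present, nothing has to be relayed from one center to another; the task is only to put five substituents on the right atoms of a 6-5 bicycle. The benzenoid bromines cannot be placed cleanly by brominating an indole, which reacts in the pyrrole ring first and then discriminates poorly among C4 to C7, so they should arrive with the arene. The C2 bromine and the C3 aldehyde together form a vinylogous acyl bromide: C2 is open to nucleophilic displacement and the aldehyde to bases, hydrides and organometallics, so this pair is best released in the last operation. The two aryl C–Br bonds must pass untouched through whatever metal chemistry builds the ring. The enabling feature is that C3 lies between C2, which is at the oxidation level of a carboxamide, and the formyl carbon. The C2–C3–CHO chain therefore maps onto a 3-alkoxyacryloyl group on N1, so the C3–C3a bond can be closed from an ortho-halogenated anilide of that acid, and the ring so formed holds both oxygenated carbons in masked form.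

## Retrosynthesis

**C2–Br bond and the aldehyde, 8 to 6.** The last cut removes the C2–Br bond and returns the aldehyde to an enol ether. Target 8 is then the product of dehydrative bromination of (Z)-5,6-dibromo-3-(ethoxymethylene)-1-methylindolin-2-one 6, through the ethoxycarbenium salt 7, which water cleaves. The neighbouring options are weaker. Electrophilic bromination at C2 of a 3-formylindole works against the deactivating aldehyde, and C2 lithiation would collide with bromine–lithium exchange at C5 and C6. Bromoformylation of the parent oxindole would reach 8 as directly, but that oxindole lacks the formyl carbon and needs a ring closure of its own; it is kept in reserve. Lactam 6 has one C–Br bond less and no free aldehyde. The forward step must activate the lactam oxygen and send bromide to C2; aromatization to the indole drives it.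

**C3–C3a bond, 6 to 5.** Cutting the bond between the arene and C3 opens the lactam to the acyclic anilide 5, (E)-N-(4,5-dibromo-2-iodophenyl)-3-ethoxy-N-methylacrylamide. A cut at N1–C7a would need a separate C-arylation first. A cut at N1–C2 would need an arylacetic acid that already carries the formyl equivalent. The chosen cut uses the amide as the tether and lets one three-carbon acid supply C2, C3 and the formyl carbon intact. It removes the only ring and the only skeletal C–C bond made in the synthesis. The forward step must insert at C–I and leave both C–Br bonds alone, and it must close 5-exo, not 6-endo.

**N–CH3 bond, 5 to 4.** The methyl group is removed next, giving the secondary anilide 4. Methylation is placed after acylation because alkylating an anilide anion stops cleanly at one methyl group, whereas monomethylation of a primary aniline does not. The tertiary anilide is also the rotamer the ring closure needs. The forward step asks only for N- over O-alkylation.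

**Amide bond, 4 to 2 and 3.** Cleaving the amide gives 4,5-dibromo-2-iodoaniline 2 and (E)-3-ethoxyacryloyl chloride 3, a commercial acid chloride that brings the E enol ether ready-made. The forward step is an acylation of a weakly nucleophilic, ortho-substituted aniline.

**C–I bond, 2 to 1.** Removing iodine leads to commercial 3,4-dibromoaniline 1. The iodine marks the carbon that becomes C3a; placing it ortho to nitrogen and para to one bromine fixes the 5,6-dibromo pattern of the indole. The forward step needs mono-iodination at the unflanked ortho position.

## Roads not taken

**Alternative 1:** This road cuts three bonds of the benzene ring (C3a–C7a, C4–C5, C6–C7). A CpCo(CO)2-mediated [2+2+2] cycloaddition would join diyne A1 (methyl but-3-yn-1-yl(ethynyl)carbamate) with bis(trimethylsilyl)acetylene A2 to give methyl 5,6-bis(trimethylsilyl)indoline-1-carboxylate A3, closing the five-membered nitrogen ring and the arene together. The silyl groups would later be exchanged for bromine by ipso-substitution. Its merit is real: the 5,6-pattern is fixed by construction, and no carbon–halogen bond exists while a transition metal is at work. In both respects it is at least as secure as the chosen plan, which sets against it one site-selective iodination of 1 and the rate gap between C–I and C–Br in oxidative addition. The price is length and an unsolved end game. A1 is a sensitive terminal ynamide that takes several steps to make, and the cyclization needs a large excess of A2. A3 is still an indoline carbamate, so two bromodesilylations, dehydrogenation, exchange of the carbamate for N-methyl, C3 formylation and C2 bromination remain. The last of these is the problem that the lactam carbonyl of 6 solves; A3 holds C2 and C3 at the hydrocarbon level.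

**Alternative 2:** Here both benzenoid C–Br bonds are cut together. Fluoride-induced elimination (CsF) from silyl triflate A4 (3-formyl-1-methyl-6-(trimethylsilyl)-1H-indol-5-yl trifluoromethanesulfonate) would generate the 5,6-indolyne A5, and Li2CuBr4 would add two bromine atoms across the strained bond to give 5,6-dibromo-1-methyl-1H-indole-3-carbaldehyde A6. The bromines enter late, so nothing halogenated has to survive earlier steps. Because the same atom ends on both aryne carbons, the usual regiochemical question of indolyne additions does not arise. On this point the alternative is better than the chosen plan, which carries two bromines through a palladium step and relies on faster insertion into C–I. The weaknesses lie on both sides of the key step. A4 needs an indole with oxygen at C5 and silicon at C6, a preparation longer than the whole chosen route. Vicinal dibromination of an aryne is less reliable than trapping by a single nucleophile, and protonation of the intermediate aryl-copper species would leave monobromides that are hard to remove. A6 still lacks the C2 bromine, which would have to go onto an electron-poor 3-formylindole in the presence of two aryl bromides. The chosen plan releases the C2 bromide and the aldehyde in one operation from 6.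

**Alternative 3:** This road cuts N1–C7a. Thermolysis of azidocinnamate A7 (ethyl (Z)-2-azido-3-(3,4-dibromophenyl)acrylate) expels nitrogen, and the vinyl nitrene closes onto an ortho carbon to give ethyl 5,6-dibromo-1H-indole-2-carboxylate A8 (Hemetsberger indole synthesis). The ester is meant to be replaced by bromine later. The road is short as far as the indole, since A7 arises in one condensation. It uses inexpensive materials and no transition metal, so the aryl bromides are never at risk. In cost and in halogen safety it is better than the chosen plan. Against this, the nitrene can close onto either ortho carbon of the 3,4-dibromophenyl ring. Closure next to bromine gives the 6,7-dibromo isomer A9, and only a steric preference separates the two paths. In the chosen plan the iodine of 5 names the carbon that becomes C3a. The azide is also a thermal hazard on scale. The ester is a poor stand-in for bromine: saponification, bromodecarboxylation, N-methylation and C3 formylation still follow A8, in an awkward order because the formyl group deactivates C2. The chosen plan is complete in five steps, which this road cannot match once the steps after A8 are counted.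

Key step: step 4

Remark on the chemistry: the exocyclic double bond of 6 is drawn Z, as syn insertion and syn elimination from the E-acrylamide 5 would deliver it. Any later equilibration is of no consequence, since this element disappears in step 5.

## Route

Step 1
Reactants: 1 3,4-dibromoaniline
Product: 2 4,5-dibromo-2-iodoaniline
Conditions: NIS (1.05 equiv), AcOH, rt
Reagents that add atoms: N-iodosuccinimide, O=C1CCC(=O)N1I
Why: Electrophilic aromatic iodination directed by the amino group; the para position carries bromine and one ortho position is flanked by bromine, so a single equivalent should iodinate the open ortho carbon and stop at mono-substitution.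

Step 2
Reactants: 2 4,5-dibromo-2-iodoaniline; 3 (E)-3-ethoxyacryloyl chloride
Product: 4 (E)-N-(4,5-dibromo-2-iodophenyl)-3-ethoxyacrylamide
Conditions: pyridine (3 equiv), THF, 0 °C to rt
Reagents that add atoms: none
Why: N-acylation of an aniline by an acid chloride with pyridine as acid scavenger; the acid chloride is reactive enough for a deactivated aniline, and the E enol ether is left alone because no free acid builds up.

Step 3
Reactants: 4 (E)-N-(4,5-dibromo-2-iodophenyl)-3-ethoxyacrylamide
Product: 5 (E)-N-(4,5-dibromo-2-iodophenyl)-3-ethoxy-N-methylacrylamide
Conditions: NaH, DMF, 0 °C; MeI, 0 °C to rt
Reagents that add atoms: iodomethane, CI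
Why: Deprotonation of the acidic anilide N–H and SN2 alkylation of the sodium amidate; the soft electrophile and sodium counter-ion favour N- over O-methylation.

Step 4
Reactants: 5 (E)-N-(4,5-dibromo-2-iodophenyl)-3-ethoxy-N-methylacrylamide
Product: 6 (Z)-5,6-dibromo-3-(ethoxymethylene)-1-methylindolin-2-one
Conditions: Pd(OAc)2 (5 mol %), PPh3 (10 mol %), Et3N (2 equiv), MeCN, 70 °C
Reagents that add atoms: none
Why: Intramolecular Mizoroki–Heck reaction, the closest known class being the 5-exo cyclization of ortho-halo N-alkyl acrylanilides to 3-alkylidene oxindoles. PPh3 reduces Pd(OAc)2 to zerovalent palladium, which inserts into the C–I bond of 5. Syn carbopalladation then delivers the aryl group to the acrylamide α-carbon (5-exo-trig), which forms C3–C3a, closes the lactam ring and leaves palladium on the ethoxy-bearing exocyclic carbon. Rotation about the exocyclic C–C bond brings the C3 hydrogen syn to palladium, β-hydride elimination releases 6, and Et3N returns the hydridopalladium iodide to zerovalent palladium. No stereocenter is created; syn addition and syn elimination from the E-alkene imply the Z enol ether, a geometry the route does not need. Two selectivities are required: insertion at iodine and not at either bromine, which the much weaker C–I bond secures with a PPh3-ligated catalyst at 70 °C, and 5-exo over 6-endo closure, which the three-atom amide tether and the N-methyl anilide rotamer (aryl group syn to the acyl substituent) secure. Silver and thallium additives are left out on purpose, so that the halide-bound neutral pathway operates and the polarization of the enol ether, which in a cationic pathway would draw the aryl group to the oxygen-bearing carbon, has little say.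

Step 5
Reactants: 6 (Z)-5,6-dibromo-3-(ethoxymethylene)-1-methylindolin-2-one
Product: 8 2,5,6-tribromo-1-methyl-1H-indole-3-carbaldehyde, via oxocarbenium dibromophosphate 7 (not isolated)
Conditions: POBr3 (2 equiv), ClCH2CH2Cl, 70 °C; then H2O, 0 °C to rt
Reagents that add atoms: phosphorus oxybromide, O=P(Br)(Br)Br; water, O
Why: Deoxygenative bromination of a lactam by POBr3, as in the closing stage of the Vilsmeier–Haack haloformylation of oxindoles and the conversion of 3-acyl oxindoles into 2-halo-3-acylindoles. The lactam oxygen of the vinylogous ester is phosphorylated, bromide adds at C2 and expels dibromophosphate with aromatization, and the ethoxycarbenium ion 7 is hydrolysed to the aldehyde on aqueous work-up.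

## Compound list

1 | 3,4-dibromoaniline | Nc1ccc(Br)c(Br)c1 | starting material
2 | 4,5-dibromo-2-iodoaniline | Nc1cc(Br)c(Br)cc1I | intermediate
3 | (E)-3-ethoxyacryloyl chloride | CCO/C=C/C(=O)Cl | starting material
4 | (E)-N-(4,5-dibromo-2-iodophenyl)-3-ethoxyacrylamide | CCO/C=C/C(=O)Nc1cc(Br)c(Br)cc1I | intermediate
5 | (E)-N-(4,5-dibromo-2-iodophenyl)-3-ethoxy-N-methylacrylamide | CCO/C=C/C(=O)N(C)c1cc(Br)c(Br)cc1I | intermediate
6 | (Z)-5,6-dibromo-3-(ethoxymethylene)-1-methylindolin-2-one | CCO/C=C1/c2cc(Br)c(Br)cc2N(C)C1=O | intermediate
7 | ethyl[(2,5,6-tribromo-1-methyl-1H-indol-3-yl)methylidene]oxonium dibromophosphate | CC[O+]=Cc1c(Br)n(C)c2cc(Br)c(Br)cc12.[O-]P(=O)(Br)Br | intermediate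
8 | 2,5,6-tribromo-1-methyl-1H-indole-3-carbaldehyde | Cn1c(Br)c(C=O)c2cc(Br)c(Br)cc21 | target

## Step count and risks

Total steps: 5. Longest linear sequence: 5 steps (1 to 2 to 4 to 5 to 6 to 8).

**Step 4 (key step).** The aryl group may be transferred to the ethoxy-bearing carbon (6-endo closure), which the polarization of the enol ether favours electronically. Carbopalladation of the donor-substituted alkene may also be slow enough that oxidative addition into a C–Br bond and hydrodehalogenation begin to compete. The fallback takes the alkene out of the ring-closing event and makes the same C3–C3a bond by enolate arylation. It sets out from 2. Reductive monomethylation (paraformaldehyde, NaOMe, MeOH, reflux; then NaBH4) should give 4,5-dibromo-2-iodo-N-methylaniline F1. Acetylation (AcCl, pyridine, CH2Cl2) should give N-(4,5-dibromo-2-iodophenyl)-N-methylacetamide F2. Palladium-catalysed intramolecular α-arylation of the amide enolate (Pd(OAc)2, PCy3, NaOtBu, dioxane, 50 °C) should give 5,6-dibromo-1-methylindolin-2-one F3. Vilsmeier–Haack bromoformylation of F3 (POBr3, DMF, CHCl3, reflux; then H2O) would install the C2 bromine and the C3 aldehyde together and come back to the route at 8.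

**Step 5.** Hydrogen bromide formed from adventitious water may cleave the enol ether before the lactam is activated. The resulting hydroxymethylene lactam can then be phosphorylated at the exocyclic oxygen, so that bromide is delivered to the exocyclic carbon and not to C2. A slow or warm work-up may also allow displacement of the activated C2 bromide by water. The fallback sets out from 6. Dimethylamine (THF, rt) exchanges the ethoxy group by addition–elimination to give (E)-5,6-dibromo-3-[(dimethylamino)methylene]-1-methylindolin-2-one F4, the intermediate through which the Vilsmeier–Haack haloformylation of oxindoles runs. POBr3 in CHCl3 at reflux then converts the lactam into the 2-bromoindole, and aqueous hydrolysis of the iminium salt comes back to the route at 8. The amino group is not cleaved by acid as the ether is, and it leaves the lactam oxygen as the only site open to phosphorylation. Either geometric isomer of F4 would serve.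

**Step 1.** A second iodination at the flanked ortho position, or oxidation of the free aniline by the iodinating agent, may erode the material balance and complicate purification. The fallback replaces electrophilic substitution on the free aniline by amide-directed C–H iodination. It sets out from 1. Acetylation (Ac2O, AcOH) gives N-(3,4-dibromophenyl)acetamide F5. Cyclopalladation by divalent palladium at the less hindered ortho C–H, followed by iodination (Pd(OAc)2 5 mol %, NIS, TsOH·H2O, toluene, rt), gives N-(4,5-dibromo-2-iodophenyl)acetamide F6. Hydrolysis (KOH, EtOH/H2O, reflux) comes back to the route at 2. Palladium does not fall to the zerovalent state in this cycle, so the aryl bromides are not at risk, and a second iodination is blocked because the remaining ortho hydrogen is flanked by bromine.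

## Further compounds

F1 | step 4 | 4,5-dibromo-2-iodo-N-methylaniline | CNc1cc(Br)c(Br)cc1I
F2 | step 4 | N-(4,5-dibromo-2-iodophenyl)-N-methylacetamide | CC(=O)N(C)c1cc(Br)c(Br)cc1I
F3 | step 4 | 5,6-dibromo-1-methylindolin-2-one | CN1C(=O)Cc2cc(Br)c(Br)cc21
F4 | step 5 | (E)-5,6-dibromo-3-[(dimethylamino)methylene]-1-methylindolin-2-one | CN(C)/C=C1/C(=O)N(C)c2cc(Br)c(Br)cc21
F5 | step 1 | N-(3,4-dibromophenyl)acetamide | CC(=O)Nc1ccc(Br)c(Br)c1
F6 | step 1 | N-(4,5-dibromo-2-iodophenyl)acetamide | CC(=O)Nc1cc(Br)c(Br)cc1I
A1 | alternative 1 | methyl but-3-yn-1-yl(ethynyl)carbamate | COC(=O)N(C#C)CCC#C
A2 | alternative 1 | bis(trimethylsilyl)acetylene | C[Si](C)(C)C#C[Si](C)(C)C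
A3 | alternative 1 | methyl 5,6-bis(trimethylsilyl)indoline-1-carboxylate | COC(=O)N1CCc2cc([Si](C)(C)C)c([Si](C)(C)C)cc21
A4 | alternative 2 | 3-formyl-1-methyl-6-(trimethylsilyl)-1H-indol-5-yl trifluoromethanesulfonate | Cn1cc(C=O)c2cc(OS(=O)(=O)C(F)(F)F)c([Si](C)(C)C)cc21
A5 | alternative 2 | 1-methyl-5,6-didehydro-1H-indole-3-carbaldehyde (5,6-indolyne) | CN1C=C(C=O)C2=CC#CC=C21
A6 | alternative 2 | 5,6-dibromo-1-methyl-1H-indole-3-carbaldehyde | Cn1cc(C=O)c2cc(Br)c(Br)cc21
A7 | alternative 3 | ethyl (Z)-2-azido-3-(3,4-dibromophenyl)acrylate | CCOC(=O)/C(N=[N+]=[N-])=C/c1ccc(Br)c(Br)c1
A8 | alternative 3 | ethyl 5,6-dibromo-1H-indole-2-carboxylate | CCOC(=O)c1cc2cc(Br)c(Br)cc2[nH]1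
A9 | alternative 3 | ethyl 6,7-dibromo-1H-indole-2-carboxylate | CCOC(=O)c1cc2ccc(Br)c(Br)c2[nH]1
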